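The numbers of this flask were set for the occasion; no experiment stands behind them.

The second end groups had a decomposition half-life of 0.46 h against a feed of 10 h, so I reckoned this flask as a race early in the feed.

    first end groups + one-sided end groups → capped ends (k1 = 81 M⁻¹ h⁻¹)
    first end groups + second end groups → links (k2 = 24 M⁻¹ h⁻¹)
    links ⇌ isomer of the product (K3 = 0.33, k3 = 2.4 h⁻¹)
    second end groups → decomposed reagent (k4 = 1.5 h⁻¹)

first end groups 0.050 M (fed, over 10 h); second end groups 0.0490 M; one-sided end groups 5.00 mM; time 8.0 d

1. which holds at 8.0 d: what has brought the reaction to rest, or that it has not come to rest (it is still moving / all of the first end groups has reacted / forward and back rates have come level / the second end groups has run out first)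
2. share of the first end groups used up at 8.0 d
3. links at 8.0 d, in percent of the first end groups charged
4. capped ends at 8.0 d, in percent of the first end groups charged

- the reaction counts as stopped when no species that holds the first end groups changes by six tenths of a point or more over the second half of the time
- run time (flask): 8.0 d

I first asked what an error in each number would do. The capped share follows the charges one for one: one-sided end groups were the smaller charge, so capped ends could reach 10.0%. An error in 81 M⁻¹ h⁻¹ moved the time of capping, not its end, because the half-life of first end groups by that step, with one-sided end groups held at their charge, 0.071 d, was short against the run. The isomer step relaxes with a half-life of 0.0717 h, so its rate constant could be poor, but 0.33 had to be right. The decomposition constant 1.5 h⁻¹ had to be known well, for it stands in both factors of the denominator below.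

First end groups entered at a steady rate and drained by a pseudo-first-order constant λ, while second end groups decayed at 1.5 h⁻¹. I held one-sided end groups at their charge and counted second end groups at 0.5 of theirs, a rough mean over their short life:

λ = 81 M⁻¹ h⁻¹ × [one-sided end groups] + 0.5 × 24 M⁻¹ h⁻¹ × [second end groups] = 0.993 h⁻¹

share = 24 M⁻¹ h⁻¹ × 0.0490 M / (10 h × 1.5 h⁻¹ × (1.5 h⁻¹ + 0.993 h⁻¹)) = 3.14%

This capture share is the part of the charged first end groups that second end groups bind before decomposing. Adding 10.0% gave me a conversion of 13.1%, and dividing by 1 + 0.33 gave links of 2.36%.

The forecast named the second end groups has run out first, with conversion 13.3%, links 2.5% and capped ends 10%, “leaving the rest of the first end groups stranded unreacted”. My conversion stood lower.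

The flask gave the second end groups has run out first, with 0% left, conversion 13.4%, links 2.53% and capped ends 10.0%. At 0.0184 d in the flask, the rate of decomposition over the rate of link formation stood at 36. Conversion beyond capped ends came to 3.4 percentage points, where the capture share stood at 3.14%. For the neighbour flask with 0.012 M of second end groups, the same lines gave λ = 0.549 h⁻¹ and a capture share of 0.937%, hence links of 0.705%; that neighbour flask gave 0.693%.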